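Ring C is a cyclopentane-1,3-dione whose carbonyl-level carbon C2′ lies between the alkylidene carbon C1′ and the doubly activated C3′. The route therefore cuts C1′–C2′ and C2′–C3′ and brings C2′ in as carbon monoxide: one palladium-catalysed carbonylative annulation joins a C1′–Br bond to the C3′ carbon of a β-keto ester, closes ring C and keeps the C11=C1′ geometry set beforehand. The precursor is a triethylsilyl-protected 8-epi-drimane (rings A and B, from (+)-sclareolide) carrying at C9 a (Z)-bromoalkene whose chain ends in a tert-butyl β-keto ester, chosen so that the ester can later be removed without heat or nucleophiles. Chlorination at C5′ and desilylation follow.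

Key step: step 9

Numbering: drimane numbering for rings A and B (C1–C10, C11 on C9); ring C is C1′ (alkylidene carbon, bonded to C11), C2′ (cis to C9), C3′, C4′, C5′ (bears Cl). Open-chain precursors carry the same labels.

Remark: the target is one enol tautomer of a 1,3-dione, so the dione stage is drawn in that form, and the C5′ chloride is assumed to be configurationally stable when base and free chloride are absent.

Step 1
Reactants: 1 (+)-sclareolide
Product: 2 8-epi-sclareolide (cis-fused lactone; 8β-oxygen and 8α-methyl)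
Conditions: conc. H2SO4, HCO2H, 23 °C
Reagents that add atoms: none
Why: Acid-mediated lactone epimerisation, in which reversible alkyl–oxygen ionisation at the tertiary C8 and re-closure lead to the thermodynamically preferred cis-fused γ-lactone, inverts C8 only and so sets the 8β-oxygen, 8α-methyl configuration of the target while C5, C9 and C10 stay as in 1.

Step 2
Reactants: 2 8-epi-sclareolide
Product: 3 11-hydroxy-8-epi-sclareolide (either C11 epimer)
Conditions: KN(SiMe3)2, THF, −78 °C; then 2-(phenylsulfonyl)-3-phenyloxaziridine, −78 °C; NH4Cl (aq)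
Reagents that add atoms: 2-(phenylsulfonyl)-3-phenyloxaziridine, O=S(=O)(c1ccccc1)N1OC1c1ccccc1
Why: Enolate hydroxylation with an N-sulfonyloxaziridine (Davis oxidation) puts oxygen on C11 of the potassium lactone enolate, the potassium counter-ion suppressing addition to the sulfonimine by-product, and the C11 configuration is of no consequence because C11 becomes a carbonyl carbon in step 3.

Step 3
Reactants: 3 11-hydroxy-8-epi-sclareolide
Product: 5 8β-hydroxydriman-11-al (9β-CHO and 8α-methyl), via triol 4 (not isolated)
Conditions: LiAlH4, THF, 0 → 23 °C, aqueous work-up; then NaIO4, THF/H2O, 0 → 23 °C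
Reagents that add atoms: none
Why: LiAlH4 reduction of the lactone to the 8,11,12-triol is followed by Malaprade glycol cleavage with NaIO4, which cuts only the vicinal C11–C12 diol (C12 leaves as formaldehyde) and not the 1,3-related tertiary C8 alcohol, under near-neutral conditions that leave C9 untouched.

Step 4
Reactants: 5 8β-hydroxydriman-11-al
Product: 6 8β-(triethylsilyloxy)driman-11-al
Conditions: Et3SiOTf, 2,6-lutidine, CH2Cl2, −78 → 0 °C
Reagents that add atoms: triethylsilyl trifluoromethanesulfonate, CC[Si](CC)(CC)OS(=O)(=O)C(F)(F)F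
Why: Silylation of a hindered tertiary alcohol with a silyl triflate and 2,6-lutidine, a base too weak and hindered to enolise the aldehyde, keeps C9 intact and gives the ether that later shields O8 from the phosphorus and zinc reagents and from the acylpalladium of step 9.

Step 5
Reactants: 6 8β-(triethylsilyloxy)driman-11-al
Product: 7 dibromoalkene (C9–C11H=CBr2 on the silylated drimane)
Conditions: PPh3, CBr4, Zn dust, CH2Cl2, 23 °C (ylide pre-formed); then 6, 0 → 23 °C
Reagents that add atoms: carbon tetrabromide, BrC(Br)(Br)Br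
Why: Ramirez–Corey–Fuchs dibromo-olefination (Wittig reaction of Ph3P=CBr2, generated with Zn so that neither Ph3PBr2 nor an amine base is present) uses a small ylide that can reach the hindered aldehyde in a non-basic medium, so C9 is not epimerised and the β-silyloxy group is not eliminated.

Step 6
Reactants: 7 dibromoalkene; 8 (2-tert-butoxy-2-oxoethyl)zinc bromide
Product: 9 tert-butyl (Z)-bromoalkenyl ester (C9–C11H=C1′(Br)–C5′H2–CO2t-Bu; Br cis to C9)
Conditions: 8 (BrZnCH2CO2t-Bu in Et2O), Pd(P(t-Bu)3)2 (cat.), THF, 23 °C
Reagents that add atoms: (2-tert-butoxy-2-oxoethyl)zinc bromide (8), CC(C)(C)OC(=O)C[Zn]Br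
Why: In this Negishi coupling of a zinc ester enolate (Reformatsky reagent), zerovalent palladium inserts into the less hindered C–Br bond, the one trans to C9, so the acetate arm enters trans to C9 and the bromine left behind is cis to C9 (Z), while the second C–Br bond, shielded by the substituents of C8 and C10, should not react at 23 °C.

Step 7
Reactants: 9 tert-butyl (Z)-bromoalkenyl ester
Product: 11 (Z)-bromoalkenyl carboxylic acid (C9–C11H=C1′(Br)–C5′H2–CO2H), via trimethylsilyl ester 10 (not isolated)
Conditions: Me3SiOTf, 2,6-lutidine, CH2Cl2, 0 °C; then pH 4 aqueous buffer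
Reagents that add atoms: none
Why: Silyl-triflate-mediated tert-butyl ester cleavage (O-silylation, loss of the tert-butyl group as isobutene, hydrolysis of the silyl ester on work-up) frees the acid without protic acid, so the silyl ether stays, and without base, so the β,γ-double bond does not migrate and HBr is not eliminated.

Step 8
Reactants: 11 (Z)-bromoalkenyl carboxylic acid; 12 mono-tert-butyl malonate
Product: 15 tert-butyl (Z)-bromoalkenyl β-keto ester (C9–C11H=C1′(Br)–C5′H2–C4′(=O)–C3′H2–CO2t-Bu; Br cis to C9), via acyl imidazolide 13 (not isolated), via magnesium malonate 14 (not isolated)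
Conditions: 11, CDI, THF, 23 °C; 12, n-Bu2Mg, THF, 0 → 23 °C; combined, 23 → 40 °C; cold 0.5 M HCl work-up
Reagents that add atoms: mono-tert-butyl malonate (12), CC(C)(C)OC(=O)CC(=O)O
Why: In the Masamune–Brooks homologation (a decarboxylative Claisen condensation) the acyl imidazolide C-acylates the magnesium chelate of the malonate half-ester and the adduct loses CO2, which gives the β-keto ester under near-neutral conditions that leave the (Z)-bromoalkene, its β,γ-position and the silyl ether alone.

Step 9
Reactants: 15 tert-butyl (Z)-bromoalkenyl β-keto ester; 16 carbon monoxide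
Product: 17 tert-butyl 4-alkylidenecyclopentane-1,3-dione-2-carboxylate (ring C closed: C1′=C11H–C9 with C2′=O cis to C9; C3′H–CO2t-Bu; C4′=O; C5′H2)
Conditions: Pd(OAc)2 (5 mol %), Xantphos (6 mol %), CO (1 atm), MgCl2, Et3N, MeCN, 70 °C; cold aqueous citric acid work-up
Reagents that add atoms: carbon monoxide (16), [C-]#[O+]
Why: Pd(OAc)2 and Xantphos give zerovalent palladium, which inserts into the C1′–Br bond with retention; CO then inserts to an acylpalladium (divalent palladium) whose acyl carbon C2′ is cis to C9, the C3′ carbon of the magnesium-chelated β-keto ester enolate (MgCl2/Et3N) attacks C2′, and Et3N takes up HBr. The closest known reaction type is the palladium-catalysed carbonylative C-acylation of 1,3-dicarbonyl compounds by organic halides, including its intramolecular version in which an acylpalladium is trapped by a tethered stabilised enolate. Ring C closes in the 5-exo-trig mode at the acyl carbon (equivalently by reductive elimination from a six-membered acyl(enolato)palladium chelate), so that C1′–C2′ and C2′–C3′ form in one operation. No stereocentre is created, and the C11=C1′ geometry is that of the (Z)-bromoalkene. The step needs C- over O-acylation, carbonylation before any direct coupling and an untouched C5′H2: magnesium chelation leaves C3′ as the nucleophilic site and the five-membered carbocycle is preferred to the enol lactone, direct C3′–C1′ coupling would need a four-membered ring, and the more acidic C3′–H is removed first so that the C4′ ketone does not enolise towards C5′. The O8 silyl ether keeps the 8β-oxygen from capturing the acylpalladium as a six-membered lactone.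

Step 10
Reactants: 17 tert-butyl 4-alkylidenecyclopentane-1,3-dione-2-carboxylate
Product: 20 O8-silylated deschloro dione (ring C: C2′ enol; C4′ ketone; C3′H; C5′H2), via silylated ester 18 (not isolated), via carboxylic acid 19 (not isolated)
Conditions: Me3SiOTf, 2,6-lutidine, CH2Cl2, 0 °C; then THF/aqueous citric acid (pH 3), 23 → 40 °C
Reagents that add atoms: none
Why: Silyl-triflate-mediated cleavage of the tert-butyl ester followed by hydrolysis gives the 2-carboxy-1,3-dione, a β-keto acid that loses CO2 near room temperature, so the ester leaves without nucleophile, strong base or heat and the C11=C1′ bond keeps its position and geometry while the O8 silyl ether stays.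

Step 11
Reactants: 20 O8-silylated deschloro dione
Product: 23 O8-triethylsilyl ether of the target ((5′R)-chloride), via bis(silyloxy)fulvene 21 (not isolated), via chloro silyl enol ether 22 (not isolated)
Conditions: Me3SiOTf, Et3N, Et2O, 0 °C, ammonium salt removed; then NCS, THF, −78 °C; pH 4 aqueous buffer; chromatography
Reagents that add atoms: N-chlorosuccinimide, O=C1CCC(=O)N1Cl
Why: Soft enolisation with Me3SiOTf/Et3N (the method that turns vinylogous esters into 2-silyloxydienes) converts 20, whichever enol oxygen is silylated first, into the single 2′,4′-bis(silyloxy)fulvene, and NCS (electrophilic α-chlorination of a silyl enol ether) should attack it at C5′, the terminus of the 1,3-bis(silyloxy)diene and the only site whose attack leaves a 1,3-dioxyallyl cation, whereas attack at C11 would create a cyclopentadienone-type cation; the new C5′ centre has no reliable facial bias from the distant drimane, so both C5′ epimers are expected and the (5′R) epimer is secured by chromatographic separation of these diastereomers.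

Step 12
Reactants: 23 O8-triethylsilyl ether of the target
Product: 24 CNP0279879.2 (target)
Conditions: HF (48 % aq), MeCN, 0 °C
Reagents that add atoms: none
Why: Acidic fluoride desilylation of the tertiary triethylsilyl ether is run under aqueous, base-free and chloride-free conditions, so that C5′ is neither epimerised by enolisation nor inverted by halide exchange and the C8 alcohol is not dehydrated.

Compound list

1 | (+)-sclareolide (trans-fused lactone; 8α-oxygen) | CC1(C)CCC[C@]2(C)[C@H]3CC(=O)O[C@]3(C)CC[C@@H]12 | starting material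
2 | 8-epi-sclareolide (cis-fused lactone; 8β-oxygen, 8α-methyl) | CC1(C)CCC[C@]2(C)[C@H]3CC(=O)O[C@@]3(C)CC[C@@H]12 | intermediate
3 | 11-hydroxy-8-epi-sclareolide (either C11 epimer) | CC1(C)CCC[C@]2(C)[C@H]3C(O)C(=O)O[C@@]3(C)CC[C@@H]12 | intermediate
4 | 8β,11,12-triol (C9β–CH(OH)–CH2OH, 8β-OH; either C11 epimer) | CC1(C)CCC[C@]2(C)[C@@H](C(O)CO)[C@@](C)(O)CC[C@@H]12 | intermediate
5 | 8β-hydroxydriman-11-al (5α-H, 10β-methyl, 9β-CHO, 8β-OH, 8α-methyl) | CC1(C)CCC[C@]2(C)[C@@H](C=O)[C@@](C)(O)CC[C@@H]12 | intermediate
6 | 8β-(triethylsilyloxy)driman-11-al | CC1(C)CCC[C@]2(C)[C@@H](C=O)[C@@](C)(O[Si](CC)(CC)CC)CC[C@@H]12 | intermediate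
7 | dibromoalkene, C9–C11H=CBr2, 8β-OSiEt3 | CC1(C)CCC[C@]2(C)[C@@H](C=C(Br)Br)[C@@](C)(O[Si](CC)(CC)CC)CC[C@@H]12 | intermediate
8 | (2-tert-butoxy-2-oxoethyl)zinc bromide, BrZnCH2CO2t-Bu | CC(C)(C)OC(=O)C[Zn]Br | starting material
9 | tert-butyl (Z)-bromoalkenyl ester, C9–C11H=C1′(Br)–C5′H2–CO2t-Bu, Br cis to C9 | CC1(C)CCC[C@]2(C)[C@@H](/C=C(\Br)CC(=O)OC(C)(C)C)[C@@](C)(O[Si](CC)(CC)CC)CC[C@@H]12 | intermediate
10 | trimethylsilyl ester of acid 11 | CC1(C)CCC[C@]2(C)[C@@H](/C=C(\Br)CC(=O)O[Si](C)(C)C)[C@@](C)(O[Si](CC)(CC)CC)CC[C@@H]12 | intermediate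
11 | (Z)-bromoalkenyl carboxylic acid, C9–C11H=C1′(Br)–C5′H2–CO2H | CC1(C)CCC[C@]2(C)[C@@H](/C=C(\Br)CC(=O)O)[C@@](C)(O[Si](CC)(CC)CC)CC[C@@H]12 | intermediate
12 | mono-tert-butyl malonate (3-tert-butoxy-3-oxopropanoic acid) | CC(C)(C)OC(=O)CC(=O)O | starting material
13 | acyl imidazolide of acid 11 | CC1(C)CCC[C@]2(C)[C@@H](/C=C(\Br)CC(=O)n3ccnc3)[C@@](C)(O[Si](CC)(CC)CC)CC[C@@H]12 | intermediate
14 | magnesium bis(mono-tert-butyl malonate), Mg(O2CCH2CO2t-Bu)2 | CC(C)(C)OC(=O)CC(=O)[O-].CC(C)(C)OC(=O)CC(=O)[O-].[Mg+2] | intermediate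
15 | tert-butyl (Z)-bromoalkenyl β-keto ester, C9–C11H=C1′(Br)–C5′H2–C4′(=O)–C3′H2–CO2t-Bu, Br cis to C9 | CC1(C)CCC[C@]2(C)[C@@H](/C=C(\Br)CC(=O)CC(=O)OC(C)(C)C)[C@@](C)(O[Si](CC)(CC)CC)CC[C@@H]12 | intermediate
16 | carbon monoxide | [C-]#[O+] | starting material
17 | tert-butyl 4-alkylidenecyclopentane-1,3-dione-2-carboxylate (C2′=O cis to C9, C3′–CO2t-Bu, 8β-OSiEt3) | CC1(C)CCC[C@]2(C)[C@@H](/C=C3\C(=O)C(C(=O)OC(C)(C)C)C(=O)C3)[C@@](C)(O[Si](CC)(CC)CC)CC[C@@H]12 | intermediate
18 | silylated ester: C3′–CO2SiMe3 and enol silyl ether (drawn on O4′; its position is immaterial) | CC1(C)CCC[C@]2(C)[C@@H](/C=C3\C(=O)C(C(=O)O[Si](C)(C)C)=C(O[Si](C)(C)C)C3)[C@@](C)(O[Si](CC)(CC)CC)CC[C@@H]12 | intermediate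
19 | ring C 2-carboxy-1,3-dione (C3′–CO2H) | CC1(C)CCC[C@]2(C)[C@@H](/C=C3\C(=O)C(C(=O)O)C(=O)C3)[C@@](C)(O[Si](CC)(CC)CC)CC[C@@H]12 | intermediate
20 | O8-silylated deschloro dione (C2′ enol, C4′ ketone, C5′H2) | CC1(C)CCC[C@]2(C)[C@@H](/C=C3\C(O)=CC(=O)C3)[C@@](C)(O[Si](CC)(CC)CC)CC[C@@H]12 | intermediate
21 | 2′,4′-bis(trimethylsilyloxy)fulvene (C2′=C3′ and C4′=C5′ enol ethers, C1′=C11) | CC1(C)CCC[C@]2(C)[C@@H](/C=C3\C(O[Si](C)(C)C)=CC(O[Si](C)(C)C)=C3)[C@@](C)(O[Si](CC)(CC)CC)CC[C@@H]12 | intermediate
22 | (5′R)-5′-chloro C2′ trimethylsilyl enol ether, C4′ ketone | CC1(C)CCC[C@]2(C)[C@@H](/C=C3\C(O[Si](C)(C)C)=CC(=O)[C@@H]3Cl)[C@@](C)(O[Si](CC)(CC)CC)CC[C@@H]12 | intermediate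
23 | O8-triethylsilyl ether of the target, (5′R) | CC1(C)CCC[C@]2(C)[C@@H](/C=C3\C(O)=CC(=O)[C@@H]3Cl)[C@@](C)(O[Si](CC)(CC)CC)CC[C@@H]12 | intermediate
24 | CNP0279879.2 (5S,8S,9R,10S,5′R; C9 cis to C2′) | CC1(C)CCC[C@]2(C)[C@@H](/C=C3\C(O)=CC(=O)[C@@H]3Cl)[C@@](C)(O)CC[C@@H]12 | target

Total step count: 12.
Longest linear sequence: 12 steps, from (+)-sclareolide 1 to 24; 8, 12 and 16 are purchased.

Steps most likely to fail

1. Step 9 (key step). What may go wrong: slow oxidative addition at the C1′–Br bond, which is shielded by C9, and capture of the acylpalladium at the enol oxygen of the C4′ ketone (O-acylation to an enol lactone) in place of C3′. Fallback: the two bonds are made one after the other. Setting out from 15, palladium-catalysed methoxycarbonylation (Pd(OAc)2, Xantphos, CO, MeOH, Et3N, 70 °C, no MgCl2), in which methanol captures the acylpalladium, should give the methyl ester F1 (CO2Me on C1′, cis to C9). Dieckmann condensation (KOt-Bu, THF, 0 °C), in which the C3′ enolate attacks the C2′ ester, then closes ring C and comes back to the route at 17.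

2. Step 11. What may go wrong: no facial discrimination at C5′, so that the wanted epimer is the minor one or is hard to separate; attack of the chlorinating agent at C3′; a second chlorination; decomposition of the silyloxyfulvene. Fallback: chlorination before the ester is removed, through a dianion in which C3′ is blocked. Setting out from 17, LiN(i-Pr)2 (2.2 equiv, THF, −78 °C) should form the dianion (γ-functionalisation of a 1,3-dicarbonyl dianion), which hexachloroethane chlorinates at C5′ to give the chloro ester F2 as a pair of C5′ epimers. Removal of the ester as in step 10 and separation of the epimers comes back to the route at 23. In either variant the unwanted (5′S) epimer F3 need not be lost: Zn/AcOH dechlorination returns it to 20.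

3. Step 6. What may go wrong: slow transmetalation of the zinc enolate to the hindered bromoalkenylpalladium, with protodebromination or loss of HBr to a bromoalkyne, and isomerisation of the product by the basic zinc enolate. Fallback: the two carbons enter as an allyl group and the chain is finished by changes of oxidation state. Setting out from 7, trans-selective Stille coupling with allyltributylstannane (Pd2(dba)3, tri(2-furyl)phosphine, toluene) should give the (Z)-bromodiene F4. Lemieux–Johnson cleavage of its terminal alkene (OsO4 cat., NaIO4, 2,6-lutidine, dioxane/H2O) gives the aldehyde F5. Roskamp homologation with tert-butyl diazoacetate and SnCl2 (CH2Cl2, 23 °C) comes back to the route at 15, passing over 9 and 11.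

Further compounds
F1 | step 9 | methyl ester, C9–C11H=C1′(CO2Me)–C5′H2–C4′(=O)–C3′H2–CO2t-Bu, CO2Me cis to C9 | CC1(C)CCC[C@]2(C)[C@@H](/C=C(\C(=O)OC)CC(=O)CC(=O)OC(C)(C)C)[C@@](C)(O[Si](CC)(CC)CC)CC[C@@H]12
F2 | step 11 | 5′-chloro derivative of 17 (both C5′ epimers) | CC1(C)CCC[C@]2(C)[C@@H](/C=C3\C(=O)C(C(=O)OC(C)(C)C)C(=O)C3Cl)[C@@](C)(O[Si](CC)(CC)CC)CC[C@@H]12
F3 | step 11 | (5′S) epimer of 23 | CC1(C)CCC[C@]2(C)[C@@H](/C=C3\C(O)=CC(=O)[C@H]3Cl)[C@@](C)(O[Si](CC)(CC)CC)CC[C@@H]12
F4 | step 6 | (Z)-bromodiene, C9–C11H=C1′(Br)–C5′H2–CH=CH2, Br cis to C9 | CC1(C)CCC[C@]2(C)[C@@H](/C=C(\Br)CC=C)[C@@](C)(O[Si](CC)(CC)CC)CC[C@@H]12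
F5 | step 6 | (Z)-bromoalkenyl aldehyde, C9–C11H=C1′(Br)–C5′H2–C4′HO | CC1(C)CCC[C@]2(C)[C@@H](/C=C(\Br)CC=O)[C@@](C)(O[Si](CC)(CC)CC)CC[C@@H]12
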